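All constants were set for the occasion; the run is a simulation.

A small charge of D, 0.700 equiv on Z, has two takers, and the Z.D made is the part of that charge which reaches Z.

    2 Z ⇌ Z2, settled at all times (K1 = 850 M⁻¹)
    Z + D → Z.D (k2 = 240 M⁻¹ min⁻¹)
    D + Q → D.Q (k3 = 5.9 M⁻¹ min⁻¹)

common to all: Z 0.064 M; D 0.700 equiv; Q 0.0640 M

| flask | remark | time |
|---|---|---|
| Thursday's | one stirred flow tank at steady state, fed with the mixture as stated, mean residence time 3.00 h |  |
| Friday's | plug flow through a tube for 1.0 h, no back-mixing | 1.0 h |
| Wednesday's | one stirred flow tank at steady state, fed with the mixture as stated, mean residence time 1.0 h |  |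
| Tuesday's | everything together in a closed stirred flask, run for 1.0 h | 1.0 h |

- percentages count the Z that a species holds: one Z2 counts as two
- a doubled species enters its step squared and goes two at a time
- the stated concentrations are those of everything mixed, before any reaction; amounts are the same in each set-up
- run time (Friday's): 1.0 h

- the set-up with the highest amount of Z.D at the outlet or at the end, in percent of the Z put in ("none" if the first two lie within 2 percentage points) (Thursday's / Friday's / Wednesday's / Tuesday's / none)
- amount of Z.D at the outlet or at the end, in percent of the Z put in, Thursday's
- amount of Z.D at the outlet or at the end, in percent of the Z put in, Friday's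
- amount of Z.D at the outlet or at the end, in percent of the Z put in, Wednesday's
- amount of Z.D at the outlet or at the end, in percent of the Z put in, Tuesday's

The quantity to watch is the split ratio, a selectivity factor: the rate constant of Z + D times free Z, over the rate constant of D + Q times Q. A fraction ratio/(1 + ratio) of the D consumed becomes Z.D. Free Z is what the fast balance leaves outside Z2, two Z to each Z2, so the ratio has to be solved at both ends of the run and joined.

Start: free Z 0.00585 M, ratio 3.72, share to Z.D 78.8%.

That share held throughout: Z.D 55.2%.

End, built on that figure: free Z 0.00382 M, Q 0.0545 M, ratio 2.85, share 74.1%.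

Mean of the two shares: Z.D 53.5%.

The weak link is that end state, since it rests on a figure higher than the joined one. Reforged on the joined figure:

End: free Z 0.00390 M, Q 0.0534 M, end ratio 2.97, share 74.8%.

Friday's tube and Tuesday's flask: Z.D 53.8%.

Even at the end D lives 0.799 min, so within the hour of Friday's tube D, the limiting reagent, is taken as consumed. A tank holds its outlet mixture, so its D meets the end ratio, which gives 52.4% for Thursday's tank and for Wednesday's tank alike. The tube and the closed flask run one course, so this reckoning commits to a tie at the top.

The forecast, whose figures differ from this reckoning's for the tube, the closed flask and Wednesday's tank, gave 53.9% for Friday's tube, 53.9% for Tuesday's flask, 52.4% for Thursday's tank, 52% for Wednesday's tank and best none, holding that “the tanks lose only a point or two”.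

The simulation gives 54.0% for Friday's tube, 54.0% for Tuesday's flask, 52.4% for Thursday's tank and 52.0% for Wednesday's tank, so best is none. Wednesday's tank still holds D at 5.82 × 10⁻⁴ M, more than the 1.97 × 10⁻⁴ M in Thursday's tank. Put on the D consumed in Wednesday's tank, the end ratio of 2.97 gives 51.7%, and that tank reads 52.0%.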